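**Strategy.** Ring B is assembled by a [3+3] annulation that makes C5–C6 and C8–C9 (labdane numbering). A C6–C7–C8 unit that already carries C17 is joined to ring A, where C5 and C9 both flank the quaternary C10. The key step uses a C4 ketone (later the gem-dimethyl carbon) as its silyl enol ether to make C5 nucleophilic. This adds to methyl 2-oxobut-3-enoate (Mukaiyama–Michael) and, in the same flask, the freed α-keto ester closes onto the C9=C11 alkene by a carbonyl-ene reaction. The precursor is a monocyclic 3-alkenyl-3-methylcyclohexenyl silyl ether from an asymmetric conjugate addition; the side chain comes from (S)-citronellol.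

Key step: step 6

Remark: positions are given in labdane numbering (C17 = carboxyl carbon on C8, C18/C19 = methyls on C4, C20 = methyl on C10; α/β as in the usual labdane drawing). The descriptors at C5 and C10 change from R to S when the C4 ketone becomes the gem-dimethyl carbon, and the descriptor at C13 reads R only while the C11=C12 alkene is present; these are priority changes, the centres themselves are not touched. The α-keto ester made in step 5 is labile and is used as a cold solution on the day it is made.

Step 1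
Reactants: 1 (S)-citronellol
Product: 2 (S)-{[(3,7-dimethyloct-6-en-1-yl)oxy]methyl}benzene
Conditions: NaH, BnBr, n-Bu4NI (cat.), THF, 0 → 25 °C
Reagents that add atoms: benzyl bromide, BrCc1ccccc1
Why: Williamson ether synthesis protects the primary alcohol as a benzyl ether that withstands the strong base, aluminium hydride and Lewis acids of steps 3–6; the stereocentre (future C13) is not touched.

Step 2
Reactants: 2 (S)-{[(3,7-dimethyloct-6-en-1-yl)oxy]methyl}benzene
Product: 3 (S)-6-(benzyloxy)-4-methylhexanal
Conditions: O3, CH2Cl2, −78 °C (indicator end point); then PPh3, −78 → 25 °C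
Reagents that add atoms: ozone, [O-][O+]=O
Why: Ozonolysis with reductive work-up cleaves the trisubstituted alkene, so that the aldehyde carbon is the future C9.

Step 3
Reactants: 3 (S)-6-(benzyloxy)-4-methylhexanal
Product: 5 (S)-{[(3-methylhex-5-yn-1-yl)oxy]methyl}benzene, via alkenyl nonaflate 4 (not isolated)
Conditions: n-C4F9SO2F, phosphazene base P2-Et, DMF, 0 → 25 °C
Reagents that add atoms: none
Why: O-Sulfonylation of the aldehyde enolate followed by base-induced β-elimination of the alkenyl nonaflate (one-pot aldehyde-to-alkyne dehydration) should give the terminal alkyne C9≡C11 with unchanged carbon count and an untouched γ-stereocentre.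

Step 4
Reactants: 5 (S)-{[(3-methylhex-5-yn-1-yl)oxy]methyl}benzene; 6 3-methylcyclohex-2-en-1-one
Product: 9 ({(3R)-3-[(1E,4S)-6-(benzyloxy)-4-methylhex-1-en-1-yl]-3-methylcyclohex-1-en-1-yl}oxy)trimethylsilane, via alkenylalane 7 (not isolated), via aluminium enolate 8 (not isolated)
Conditions: i-Bu2AlH, heptane, 50 °C; then 6, Cu(O2CC4H3S) (10 mol %), chiral phosphinamine ligand Ph2P–N[CH(CH3)Ph]2 (enantiomer that leads to (3R)-9), Et2O, −10 °C; then Me3SiOTf, −10 → 25 °C
Reagents that add atoms: trimethylsilyl trifluoromethanesulfonate, C[Si](C)(C)OS(=O)(=O)C(F)(F)F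
Why: syn-Hydroalumination gives the (E)-alkenylalane, copper-catalysed asymmetric conjugate addition transfers the alkenyl group to the β-carbon under ligand control to set the quaternary stereocentre (future C10), and O-silylation traps the enolate regiospecifically towards the future C5.

Step 5
Reactants: 10 methyl 2-hydroxybut-3-enoate (racemic)
Product: 11 methyl 2-oxobut-3-enoate
Conditions: 1,1,1-triacetoxy-1,1-dihydro-1,2-benziodoxol-3(1H)-one, CH2Cl2, 0 → 25 °C; filtered, kept as a solution at −20 °C
Reagents that add atoms: none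
Why: Hypervalent-iodine oxidation of the allylic α-hydroxy ester should give the reactive β,γ-unsaturated α-keto ester, which is used at once to avoid hetero-Diels–Alder dimerisation.

Step 6
Reactants: 9 ({(3R)-3-[(1E,4S)-6-(benzyloxy)-4-methylhex-1-en-1-yl]-3-methylcyclohex-1-en-1-yl}oxy)trimethylsilane; 11 methyl 2-oxobut-3-enoate
Product: 13 methyl (5R,8S,9R,10R,13R)-15-(benzyloxy)-8-hydroxy-4-oxo-18,19-dinorlabd-11(E)-en-17-oate, via keto ester 12 (not isolated)
Conditions: Sc(OTf)3 (10 mol %), (CF3)2CHOH (2 equiv), CH2Cl2, −40 → 25 °C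
Reagents that add atoms: none
Why: Sc(OTf)3 binds the 1,2-dicarbonyl unit of 11, C5 of the silyl enol ether adds to the CH2 terminus (Mukaiyama–Michael, C5–C6) and (CF3)2CHOH takes the silyl group and protonates C7 to release keto ester 12, whose C8 ketone is then activated by the same Lewis acid for an intramolecular carbonyl-ene reaction with the C9=C11 alkene, the hydrogen coming from C12 (C8–C9). The closest known reactions are Mukaiyama–Michael additions of enol silanes to β,γ-unsaturated α-keto esters and Lewis-acid carbonyl-ene cyclisations of unsaturated α-keto esters and aldehydes, including sequential conjugate-ene/carbonyl-ene [3+3] annulations of alkenes with enals. Ring B closes in a 6-exo mode with respect to both the C8=O and the C9=C11 π bonds, through a chair in which the C10 methyl is axial and the C9 substituent equatorial, which sets C9 (9α-H) from the preset C10. C8 is expected with the hydroxyl axial (8β) and the ester equatorial, because an axial ester would be 1,3-diaxial to the C10 methyl. C5 is set in the Michael step by attack anti to the pseudoaxial alkenyl group and stays epimerisable next to the C4 ketone, so that either C5 epimer should converge on the trans-fused decalone in step 7. The step needs 1,4- rather than 1,2-addition, secured by the chelated s-cis keto ester with its unhindered terminus, and ene closure rather than aldol closure from C3, secured by the non-basic conditions and the high electrophilicity of the α-keto ester.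

Step 7
Reactants: 13 methyl (5R,8S,9R,10R,13R)-15-(benzyloxy)-8-hydroxy-4-oxo-18,19-dinorlabd-11(E)-en-17-oate
Product: 14 methyl (5R,8S,9R,10R,13S)-8,15-dihydroxy-4-oxo-18,19-dinorlabdan-17-oate
Conditions: NaOMe (0.1 equiv), MeOH, 25 °C; AcOH; then H2 (1 atm), Pd(OH)2/C, MeOH, 25 °C
Reagents that add atoms: none
Why: Base equilibration at C5 (α to the C4 ketone) should favour the trans-fused decalone, in which the C9 chain stays equatorial, under thermodynamic control, and catalytic hydrogenation then saturates the C11=C12 alkene and hydrogenolyses the benzyl ether in the same flask.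

Step 8
Reactants: 14 methyl (5R,8S,9R,10R,13S)-8,15-dihydroxy-4-oxo-18,19-dinorlabdan-17-oate
Product: 15 methyl (5R,8S,9R,10R,13S)-15-acetoxy-8-hydroxy-4-oxo-18,19-dinorlabdan-17-oate
Conditions: Ac2O, pyridine, 0 → 25 °C
Reagents that add atoms: acetic anhydride, CC(=O)OC(C)=O
Why: Acylation should be selective for the primary C15 alcohol, since the tertiary, axial α-hydroxy ester at C8 is too hindered to react without a nucleophilic catalyst.

Step 9
Reactants: 15 methyl (5R,8S,9R,10R,13S)-15-acetoxy-8-hydroxy-4-oxo-18,19-dinorlabdan-17-oate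
Product: 16 methyl (5R,9R,10R,13S)-15-acetoxy-4-oxo-18,19-dinorlabd-7-en-17-oate
Conditions: MeO2C–N(−)–SO2–N(+)Et3 (inner salt), toluene, 70 °C
Reagents that add atoms: none
Why: Thermal syn-elimination (Ei) of the tertiary sulfamate can only take the cis hydrogen on C7, because the hydrogen on C9 is α and trans to the axial 8β-oxygen, so the double bond should form at C7=C8 in conjugation with the ester.

Step 10
Reactants: 16 methyl (5R,9R,10R,13S)-15-acetoxy-4-oxo-18,19-dinorlabd-7-en-17-oate
Product: 17 methyl (5S,9R,10S,13S)-15-acetoxylabd-7-en-17-oate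
Conditions: Me2Zn, TiCl4, CH2Cl2, −30 → 25 °C
Reagents that add atoms: dimethylzinc, C[Zn]C
Why: Geminal dimethylation of a ketone by Me2TiCl2, formed in the flask from Me2Zn and TiCl4 (carbonyl methylation, ionisation of the tertiary titanium alkoxide, second methyl transfer), should convert C4=O into the C4 gem-dimethyl group while the esters and the enoate are inert.

Step 11
Reactants: 17 methyl (5S,9R,10S,13S)-15-acetoxylabd-7-en-17-oate
Product: 18 (5S,9R,10S,13S)-15-acetoxylabd-7-en-17-oic acid (CNP0412535.1)
Conditions: LiI, EtOAc, reflux, dark; then 1 M HCl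
Reagents that add atoms: none
Why: Nucleophilic (SN2) demethylation by iodide attacks the methyl carbon of the hindered conjugated ester and should leave the primary acetate, which has no comparably reactive O-alkyl carbon, in place.

**Compound list**

1 | (S)-citronellol, (S)-3,7-dimethyloct-6-en-1-ol | OCC[C@@H](C)CCC=C(C)C | starting material
2 | (S)-{[(3,7-dimethyloct-6-en-1-yl)oxy]methyl}benzene | c1ccccc1COCC[C@@H](C)CCC=C(C)C | intermediate
3 | (S)-6-(benzyloxy)-4-methylhexanal | c1ccccc1COCC[C@@H](C)CCC=O | intermediate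
4 | (S)-6-(benzyloxy)-4-methylhex-1-en-1-yl nonafluorobutane-1-sulfonate (E/Z mixture, not isolated) | c1ccccc1COCC[C@@H](C)CC=COS(=O)(=O)C(F)(F)C(F)(F)C(F)(F)C(F)(F)F | intermediate
5 | (S)-{[(3-methylhex-5-yn-1-yl)oxy]methyl}benzene | c1ccccc1COCC[C@@H](C)CC#C | intermediate
6 | 3-methylcyclohex-2-en-1-one | CC1=CC(=O)CCC1 | starting material
7 | [(1E,4S)-6-(benzyloxy)-4-methylhex-1-en-1-yl]bis(2-methylpropyl)aluminium (not isolated) | c1ccccc1COCC[C@@H](C)C/C=C/[Al](CC(C)C)CC(C)C | intermediate
8 | bis(2-methylpropyl)({(3R)-3-[(1E,4S)-6-(benzyloxy)-4-methylhex-1-en-1-yl]-3-methylcyclohex-1-en-1-yl}oxy)aluminium, the aluminium enolate formed towards the future C5 (not isolated) | CC(C)C[Al](CC(C)C)OC1=C[C@@](C)(/C=C/C[C@H](C)CCOCc2ccccc2)CCC1 | intermediate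
9 | ({(3R)-3-[(1E,4S)-6-(benzyloxy)-4-methylhex-1-en-1-yl]-3-methylcyclohex-1-en-1-yl}oxy)trimethylsilane | C[Si](C)(C)OC1=C[C@@](C)(/C=C/C[C@H](C)CCOCc2ccccc2)CCC1 | intermediate
10 | methyl 2-hydroxybut-3-enoate (racemic) | C=CC(O)C(=O)OC | starting material
11 | methyl 2-oxobut-3-enoate | C=CC(=O)C(=O)OC | intermediate
12 | methyl 4-{(1R,2R)-2-[(1E,4S)-6-(benzyloxy)-4-methylhex-1-en-1-yl]-2-methyl-6-oxocyclohexyl}-2-oxobutanoate (not isolated) | COC(=O)C(=O)CC[C@H]1C(=O)CCC[C@]1(C)/C=C/C[C@H](C)CCOCc1ccccc1 | intermediate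
13 | methyl (5R,8S,9R,10R,13R)-15-(benzyloxy)-8-hydroxy-4-oxo-18,19-dinorlabd-11(E)-en-17-oate (5α-H, 8β-OH, 9α-H, 10β-CH3) | c1ccccc1COCC[C@@H](C)/C=C/[C@H]1[C@](O)(C(=O)OC)CC[C@H]2C(=O)CCC[C@]12C | intermediate
14 | methyl (5R,8S,9R,10R,13S)-8,15-dihydroxy-4-oxo-18,19-dinorlabdan-17-oate | OCC[C@@H](C)CC[C@H]1[C@](O)(C(=O)OC)CC[C@H]2C(=O)CCC[C@]12C | intermediate
15 | methyl (5R,8S,9R,10R,13S)-15-acetoxy-8-hydroxy-4-oxo-18,19-dinorlabdan-17-oate | CC(=O)OCC[C@@H](C)CC[C@H]1[C@](O)(C(=O)OC)CC[C@H]2C(=O)CCC[C@]12C | intermediate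
16 | methyl (5R,9R,10R,13S)-15-acetoxy-4-oxo-18,19-dinorlabd-7-en-17-oate | CC(=O)OCC[C@@H](C)CC[C@H]1C(C(=O)OC)=CC[C@H]2C(=O)CCC[C@]12C | intermediate
17 | methyl (5S,9R,10S,13S)-15-acetoxylabd-7-en-17-oate | CC(=O)OCC[C@@H](C)CC[C@H]1C(C(=O)OC)=CC[C@H]2C(C)(C)CCC[C@]12C | intermediate
18 | (5S,9R,10S,13S)-15-acetoxylabd-7-en-17-oic acid | CC(=O)OCC[C@@H](C)CC[C@H]1C(C(=O)O)=CC[C@H]2C(C)(C)CCC[C@]12C | target

**Step count.** Total: 11 steps. Longest linear sequence: 10 steps (steps 1–4 and 6–11; step 5 is a one-step side branch that prepares 11).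

**Steps most likely to fail**

1. Step 6. The cascade may stop after the conjugate addition, the keto ester may close by aldol reaction from C3 instead of by the ene reaction, or the hindered 1,2-disubstituted alkene may react too slowly. Fallback: the cascade is replaced by a stepwise annulation in which the two bonds are made in separate flasks, setting out from 9 and 11. The Mukaiyama–Michael addition alone (Sc(OTf)3, (CF3)2CHOH, CH2Cl2, −78 °C, cold aqueous quench) should give keto ester 12 as an isolated compound. This is then closed in a discrete carbonyl-ene step with stoichiometric Me2AlCl (CH2Cl2, −78 → 0 °C), a Lewis acid that also scavenges protons, which comes back to the route at 13. No new compound arises (F0).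

2. Step 9. Regiocontrol of the elimination is lost (double bond towards C9) if the C8 epimer with equatorial hydroxyl predominates, or the hindered tertiary alcohol is sulfamoylated too slowly. Fallback: C17 is excised and put back regiospecifically, setting out from 15. Geminal dimethylation with Me2TiCl2 (from Me2Zn and TiCl4) gives methyl 15-acetoxy-8β-hydroxylabdan-17-oate F1. LiAlH4 (THF) then reduces both esters to labdane-8β,15,17-triol F2, and NaIO4 (THF–H2O) cleaves the 8,17-diol to 15-hydroxy-17-norlabdan-8-one F3. Ac2O in pyridine gives 15-acetoxy-17-norlabdan-8-one F4. Kinetic deprotonation at the C7 methylene (KN(SiMe3)2, PhNTf2, THF, −78 °C) gives 15-acetoxy-17-norlabd-7-en-8-yl trifluoromethanesulfonate F5, and hydroxycarbonylation (Pd(OAc)2, Ph2P(CH2)3PPh2, CO, KOAc, DMF–H2O, 60 °C) comes back to the route at 18.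

3. Step 10. Ionisation at C4 may be followed by hydride shift from C5, methyl migration or elimination instead of the second methyl transfer. Fallback: the gem-dimethyl group is built through a cyclopropane before the C7=C8 bond exists, setting out from 14. Methylenation (Zn, CH2Br2, TiCl4, THF) gives methyl 8β,15-dihydroxy-4-methylidene-18,19-dinorlabdan-17-oate F6. Simmons–Smith cyclopropanation (Et2Zn, CH2I2, CH2Cl2) gives methyl 8β,15-dihydroxy-18,19-dinorlabdan-17-oate 4-spirocyclopropane F7. Hydrogenolysis of the least substituted cyclopropane bond (H2, PtO2, AcOH) gives methyl 8β,15-dihydroxylabdan-17-oate F8. Acetylation (Ac2O, pyridine) gives methyl 15-acetoxy-8β-hydroxylabdan-17-oate F1, and the syn-elimination of step 9 applied to it comes back to the route at 17.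

Further compounds
F0 | step 6 | none | none
F1 | step 9 | methyl 15-acetoxy-8β-hydroxylabdan-17-oate (5α-H, 9α-H, 10β-CH3, 13S) | CC(=O)OCC[C@@H](C)CC[C@H]1[C@](O)(C(=O)OC)CC[C@H]2C(C)(C)CCC[C@]12C
F2 | step 9 | labdane-8β,15,17-triol (5α-H, 9α-H, 10β-CH3, 13S) | OCC[C@@H](C)CC[C@H]1[C@](O)(CO)CC[C@H]2C(C)(C)CCC[C@]12C
F3 | step 9 | 15-hydroxy-17-norlabdan-8-one (5α-H, 9α-H, 10β-CH3, 13S) | OCC[C@@H](C)CC[C@H]1C(=O)CC[C@H]2C(C)(C)CCC[C@]12C
F4 | step 9 | 15-acetoxy-17-norlabdan-8-one (5α-H, 9α-H, 10β-CH3, 13S) | CC(=O)OCC[C@@H](C)CC[C@H]1C(=O)CC[C@H]2C(C)(C)CCC[C@]12C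
F5 | step 9 | 15-acetoxy-17-norlabd-7-en-8-yl trifluoromethanesulfonate (5α-H, 9α-H, 10β-CH3, 13S) | CC(=O)OCC[C@@H](C)CC[C@H]1C(OS(=O)(=O)C(F)(F)F)=CC[C@H]2C(C)(C)CCC[C@]12C
F6 | step 10 | methyl 8β,15-dihydroxy-4-methylidene-18,19-dinorlabdan-17-oate (5α-H, 9α-H, 10β-CH3, 13S) | OCC[C@@H](C)CC[C@H]1[C@](O)(C(=O)OC)CC[C@H]2C(=C)CCC[C@]12C
F7 | step 10 | methyl 8β,15-dihydroxy-18,19-dinorlabdan-17-oate 4-spirocyclopropane (5α-H, 9α-H, 10β-CH3, 13S) | OCC[C@@H](C)CC[C@H]1[C@](O)(C(=O)OC)CC[C@H]2C3(CC3)CCC[C@]12C
F8 | step 10 | methyl 8β,15-dihydroxylabdan-17-oate (5α-H, 9α-H, 10β-CH3, 13S) | OCC[C@@H](C)CC[C@H]1[C@](O)(C(=O)OC)CC[C@H]2C(C)(C)CCC[C@]12C
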